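The vessel is closed, stirred and isothermal, and it takes two charges: partner adds to substrate in two ways, either mono adduct can take a second partner to give bis adduct, and partner also decays by itself.

in all of them: substrate 0.12 M; time 40 h

| flask | partner |
|---|---|
| Monday's | 0.120 M |
| Thursday's | 0.180 M |

    partner + other mono adduct → bis adduct (k1 = 0.15 /M/h)
    partner → decomposed reagent (k2 = 0.021 /h)
    substrate + partner → other mono adduct (k3 = 0.29 /M/h)
    substrate + partner → mono adduct (k4 = 0.86 /M/h)
    partner + mono adduct → bis adduct (k5 = 0.18 /M/h)

1. which of these there is most of at the end, counted by the substrate in it, Monday's (substrate / mono adduct / bis adduct / other mono adduct)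
2. which of these there is most of at the end, counted by the substrate in it, Thursday's (substrate / mono adduct / bis adduct / other mono adduct)
3. the largest of these amounts at the end, in percent of the substrate charged, Monday's
4. the largest of these amounts at the end, in percent of the substrate charged, Thursday's

I build Monday's flask one process at a time and count x, the fraction of substrate left. With the step to mono adduct by itself, equal charges leave x at 19.5% and give 80.5% mono adduct. Adding the step to other mono adduct raises the rate constant for loss of substrate to 1.15 /M/h, with a share f of 74.8% going to mono adduct; x falls to 15.3%, and mono adduct falls to 63.3%.

Now mono adduct takes a second partner. Its making and its loss both run in proportion to partner, and so does the loss of substrate, so dividing these rates removes partner and the clock. The ratio of second addition to first, a selectivity factor, is κ = 0.157, and it gives a curve: mono adduct = f(x^κ − x)/(1 − κ). For these constants the curve crests at x = 11.1%, where its height is fx/κ.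

I now add decomposition and the last step and reckon how far x travels. Reaching x costs partner: one per substrate converted, one more per bis adduct, and (k2/K)ln(1/x) lost to decomposition. On Monday's, one pass of this balance gives x = 28.7%, with other mono adduct 16.3% and bis adduct 7.52%. The bill is 0.117 M, just inside the charge. So I commit to mono adduct at 47.5%.

On Thursday's, the crest carries other mono adduct at 18.6% and bis adduct at 17.3%. Its bill of 0.168 M is less than the charge, so I commit to mono adduct at 53.0%. The bill has no clock in it, which is the weakest point of my reckoning.

The forecast gives mono adduct at 47% on Monday's and mono adduct at 53% on Thursday's, where it says the mono adduct “gains only modestly”.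

On Monday's the simulation gives mono adduct at 47.3%. On Thursday's it gives mono adduct at 53.0%, with substrate at 10.9%, beside the crest. On Monday's, the step to mono adduct uses partner 3.2 times as fast as decomposition at 4.23 h but 1.4 times as fast at 40.0 h, with 2.8% of the partner and 29% of the substrate left. At that substrate in Monday's flask, the curve reads 47.3%. Monday's flask with 0.048 M of partner ends with 67.3% substrate, where the curve reads 23.7%, and it holds 23.7% mono adduct.

All constants are those of an exercise, and the outcome is calculated.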